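**Plan**
- Retrosynthesis: the quinone ring is cut at its two C(=O)–C(OH) bonds, one on each side of the alkylated carbon. This leaves an alkylmalonyl C3 unit (C–C(alkyl)–C) and an unsubstituted C–CH–C unit.
- Enabling feature: the ring is the double enol of a 3-alkylcyclohexane-1,2,4,5-tetraone, i.e. two 1,3-dioxygenated three-carbon units joined by two 1,2-dicarbonyl bonds. A redox-neutral union of a 1,3-bis(acyl anion) with a 1,3-bis(acyl cation) therefore gives it directly.
- Further cuts: alkylmalonic acid to the C21 acid plus CO2; the C21 chain to 15-bromopentadecanoic acid plus hex-1-yne.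
- Forward: acetylide alkylation, alkyne to E-alkene, α-carboxylation, (chlorocarbonyl)ketene, then a one-flask [3+3] annulation with dilithiated 2,2'-methylenebis(1,3-dithiane) closes the only ring; dithioketal hydrolysis unmasks the dihydroxyquinone.
- Stereochemistry: the only stereo element, the E alkene, comes from dissolving-metal reduction of the alkyne; there is no stereocentre.

Key step: step 5

Remark: the two hydroxyquinone tautomers of the target (OH and C=O exchanged pairwise) are the same compound, so the orientation in which the symmetric C3 partner adds has no consequence.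

Step 1
Reactants: 1 15-bromopentadecanoic acid; 2 hex-1-yne
Product: 4 henicos-16-ynoic acid, via hex-1-yn-1-yllithium 3 (not isolated)
Conditions: 2 (3.3 equiv), n-BuLi (3.1 equiv), THF, −78 → 0 °C; then 1 in THF/DMPU, 0 → 20 °C; aq. HCl
Reagents that add atoms: none
Why: SN2 alkylation of a lithium acetylide by a primary bromide; the first equivalent of 3 only deprotonates the acid, the lithium carboxylate is inert to the acetylide, and no stereocentre is formed.

Step 2
Reactants: 4 henicos-16-ynoic acid
Product: 5 (16E)-henicos-16-enoic acid
Conditions: Li (excess), NH3(l)/THF, −33 °C; solid NH4Cl; aq. HCl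
Reagents that add atoms: none
Why: dissolving-metal reduction of an internal alkyne, in which the vinyl radical anion and vinyl anion relax to the trans geometry before protonation, should set the E double bond; the carboxylate is not reduced.

Step 3
Reactants: 5 (16E)-henicos-16-enoic acid
Product: 7 2-[(14E)-nonadec-14-en-1-yl]propanedioic acid, via dilithium enediolate 6 (not isolated)
Conditions: LiN(i-Pr)2 (2.3 equiv), THF/DMPU, 0 → 40 °C; CO2 (g), −78 → 20 °C; cold aq. HCl
Reagents that add atoms: carbon dioxide, O=C=O
Why: C-carboxylation of a carboxylic acid dianion with CO2 should give the monosubstituted malonic acid; the new carbon carries two identical carboxyl groups, so no stereocentre arises, and cold work-up avoids decarboxylation.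

Step 4
Reactants: 7 2-[(14E)-nonadec-14-en-1-yl]propanedioic acid
Product: 9 (16E)-2-(oxomethylidene)henicos-16-enoyl chloride, via malonyl dichloride 8 (not isolated)
Conditions: SOCl2 (neat), 45 °C; evaporate; toluene, 110 °C, N2 sweep; evaporate; used crude
Reagents that add atoms: thionyl chloride, O=S(Cl)Cl
Why: acid chloride formation followed by thermal 1,2-elimination of HCl from a monosubstituted malonyl dichloride is the standard entry to (chlorocarbonyl)ketenes; it removes the acidic malonyl hydrogen while keeping two acylating carbons, and the isolated alkene is inert to SOCl2.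

Step 5
Reactants: 9 (16E)-2-(oxomethylidene)henicos-16-enoyl chloride; 10 2,2'-methylenebis(1,3-dithiane)
Product: 13 16-hydroxy-15-[(14E)-nonadec-14-en-1-yl]-1,5,9,13-tetrathiadispiro[5.1.5.3]hexadec-15-en-14-one, via dilithio bis-dithiane 11 (not isolated), via lithiated acylketene 12 (not isolated)
Conditions: 10, n-BuLi (2.1 equiv), THF, −30 °C, 3 h; −78 °C, 9 in THF added slowly at high dilution; → 0 °C; aq. NH4Cl, then dilute HCl
Reagents that add atoms: none
Why: Proposed new method: a tandem double C-acylation (formal [3+3] annulation) in which each 2-lithio-1,3-dithiane carbon of 11, an acyl anion equivalent, attacks one acyl carbon of 9; the first addition, at the ketene carbon or at the acid chloride (both paths converge after loss of LiCl), gives acylketene 12, whose ketene carbon is then attacked by the second lithiated carbon held five atoms away. The closest known reaction types are the Corey–Seebach acylation of 2-lithio-1,3-dithianes by acid chlorides and esters, the ring-forming double alkylation of this same dianion by 1,3-dihalides, and the [3+3] cyclocondensations of (chlorocarbonyl)ketenes with 1,3-dinucleophiles. The six-membered ring should close in a 6-exo-dig mode, by in-plane attack on the C=O π* of the ketene, so that the enolate C=C ends up inside the ring. No stereocentre is formed. The step needs ring closure to outrun intermolecular acylation and proton transfer: 9 has no acidic hydrogen because its central carbon is sp2, the geminal sulfur substituents favour the folded conformer, slow addition of 9 to dilute 11 keeps the electrophile scarce, and the product is a 1,3-diketone enolate that resists further addition. Regiochemistry is not an issue because 11 is symmetric.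

Step 6
Reactants: 13 16-hydroxy-15-[(14E)-nonadec-14-en-1-yl]-1,5,9,13-tetrathiadispiro[5.1.5.3]hexadec-15-en-14-one
Product: 14 2,5-dihydroxy-3-[(14E)-nonadec-14-en-1-yl]cyclohexa-2,5-diene-1,4-dione
Conditions: HgCl2 (4.5 equiv), CaCO3 (5 equiv), MeCN/H2O 4:1, 20 → 50 °C; filter; wash with 1 M HCl
Reagents that add atoms: water, O
Why: thiophilic, HgCl2-assisted hydrolysis of the two S,S-ketals (the unmasking stage of Corey–Seebach chemistry) should release a 1,2-dicarbonyl on both sides, and the resulting cyclohexane-1,2,4,5-tetraone enolises at once to the bis-vinylogous acid; buffered HgCl2 is too weak an electrophile to oxymercurate the disubstituted alkene, so the E geometry should be kept.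

**Compound list**
1 | 15-bromopentadecanoic acid | OC(=O)CCCCCCCCCCCCCCBr | starting material
2 | hex-1-yne | CCCCC#C | starting material
3 | hex-1-yn-1-yllithium (formed in the flask) | [Li]C#CCCCC | intermediate
4 | henicos-16-ynoic acid | CCCCC#CCCCCCCCCCCCCCCC(=O)O | intermediate
5 | (16E)-henicos-16-enoic acid | CCCC/C=C/CCCCCCCCCCCCCCC(=O)O | intermediate
6 | dilithium (16E)-henicosa-1,16-diene-1,1-diolate (formed in the flask) | CCCC/C=C/CCCCCCCCCCCCCC=C(O[Li])O[Li] | intermediate
7 | 2-[(14E)-nonadec-14-en-1-yl]propanedioic acid | CCCC/C=C/CCCCCCCCCCCCCC(C(=O)O)C(=O)O | intermediate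
8 | 2-[(14E)-nonadec-14-en-1-yl]propanedioyl dichloride (formed in the flask) | CCCC/C=C/CCCCCCCCCCCCCC(C(=O)Cl)C(=O)Cl | intermediate
9 | (16E)-2-(oxomethylidene)henicos-16-enoyl chloride, the alkyl(chlorocarbonyl)ketene | CCCC/C=C/CCCCCCCCCCCCCC(=C=O)C(=O)Cl | intermediate
10 | 2,2'-methylenebis(1,3-dithiane) | C(C1SCCCS1)C1SCCCS1 | starting material
11 | 2,2'-methylenebis(2-lithio-1,3-dithiane) (formed in the flask) | [Li]C1(CC2([Li])SCCCS2)SCCCS1 | intermediate
12 | (16E)-1-{2-[(2-lithio-1,3-dithian-2-yl)methyl]-1,3-dithian-2-yl}-2-(oxomethylidene)henicos-16-en-1-one (formed in the flask) | CCCC/C=C/CCCCCCCCCCCCCC(=C=O)C(=O)C1(CC2([Li])SCCCS2)SCCCS1 | intermediate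
13 | 16-hydroxy-15-[(14E)-nonadec-14-en-1-yl]-1,5,9,13-tetrathiadispiro[5.1.5.3]hexadec-15-en-14-one (2-alkyl-3-hydroxycyclohex-2-enone with a spiro 1,3-dithiane at C4 and at C6) | CCCC/C=C/CCCCCCCCCCCCCC1=C(O)C2(SCCCS2)CC2(SCCCS2)C1=O | intermediate
14 | 2,5-dihydroxy-3-[(14E)-nonadec-14-en-1-yl]cyclohexa-2,5-diene-1,4-dione | CCCC/C=C/CCCCCCCCCCCCCC1=C(O)C(=O)C=C(O)C1=O | target

**Step count and risks**

Total step count: 6. Longest linear sequence: 6 steps (1 → 4 → 5 → 7 → 9 → 13 → 14); compound 10 is used as purchased.

Steps most likely to fail:

1. Step 5 (proposed new method). What may go wrong: chain growth by intermolecular acylation instead of ring closure, or quenching of the carbanions by proton or electron transfer before the second C–C bond forms. The fallback gives up the ring-forming union and attaches the chain to the preformed ring by known radical chemistry. It sets out from hex-1-yne 2. Its lithium salt 3 is alkylated with purchased 14-bromotetradecanoic acid (OC(=O)CCCCCCCCCCCCCBr) under the conditions of step 1 to give icos-15-ynoic acid F1. Li/NH3 reduction as in step 2 should give (15E)-icos-15-enoic acid F2. DCC and H2O2 (urea adduct) in CH2Cl2 at 0 °C convert this into bis[(15E)-icos-15-enoyl] peroxide F3. Heating F3 with purchased 2,5-dihydroxy-1,4-benzoquinone (O=C1C=C(O)C(=O)C=C1O, in excess) in acetic acid at about 95 °C should C-alkylate the free ring position with the (14E)-nonadec-14-enyl radical released on decarboxylation. The fallback comes back to the route at target 14.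

2. Step 4. What may go wrong: self-condensation of the ketene while it is heated and concentrated, or incomplete loss of HCl, which would carry an acidic species into the annulation and protonate the dianion. In the fallback the ketene is no longer made thermally or isolated. Acid 7 is converted at 20 °C with oxalyl chloride and catalytic DMF in CH2Cl2 into dichloride 8, which is isolated by evaporation. Only in the annulation apparatus, at −78 °C in THF, is 8 dehydrochlorinated by one equivalent of lithium 2,2,6,6-tetramethylpiperidide (prepared from the amine and n-BuLi); its amine is too weak an acid to protonate a 2-lithio-1,3-dithiane. The cold solution of 9 is transferred at once into dianion 11. The fallback sets out from 7 and comes back at 13; it makes no compound outside the list (F0).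

3. Step 6. What may go wrong: incomplete hydrolysis of S,S-ketals that sit next to a carbonyl group, attack of the thiophilic metal on the alkene, or retention of metal by the chelating product. The fallback changes from metal activation to oxidation at sulfur. It sets out from 13, which is oxidised with H2O2 (one equivalent per dithiane) in hexafluoropropan-2-ol at 20 °C, conditions that should leave the alkene untouched, to the bis(1,3-dithiane 1-oxide) F4 (mixture of sulfoxide diastereomers). The monosulfoxides are then hydrolysed with dilute HCl in THF, the sulfur leaving as 1,2-dithiolane. The fallback comes back at target 14.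

Further compounds
F1 | step 5 | icos-15-ynoic acid | CCCCC#CCCCCCCCCCCCCCC(=O)O
F2 | step 5 | (15E)-icos-15-enoic acid | CCCC/C=C/CCCCCCCCCCCCCC(=O)O
F3 | step 5 | bis[(15E)-icos-15-enoyl] peroxide | CCCC/C=C/CCCCCCCCCCCCCC(=O)OOC(=O)CCCCCCCCCCCCC/C=C/CCCC
F0 | step 4 | none | none
F4 | step 6 | 16-hydroxy-15-[(14E)-nonadec-14-en-1-yl]-1,5,9,13-tetrathiadispiro[5.1.5.3]hexadec-15-en-14-one 1,9-dioxide (mixture of sulfoxide diastereomers) | CCCC/C=C/CCCCCCCCCCCCCC1=C(O)C2(S(=O)CCCS2)CC2(S(=O)CCCS2)C1=O
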